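Asked: how much product the flask holds at its stop time, with what excess, and whether the exchange between the substrates matters by then.

in all of them: left-handed substrate 1.5 M; right-handed substrate 1.5 M; gas 200 mM (held); free catalyst 70 mM; impurity 12 mM
- violet: racemization catalyst 50 mM; run made earlier
- ochre: racemization catalyst 110 mM; run made earlier
- flask: racemization catalyst 75 mM; time 8.0 min

| run | time / min | left-handed product / % | right-handed product / % |
|---|---|---|---|
| violet | 1.50 | 4.2 | 4.1 |
| violet | 3.00 | 9.5 | 5.7 |
| violet | 5.00 | 15.9 | 10.2 |
| violet | 6.00 | 18.5 | 9.8 |
| violet | 8.00 | 24.5 | 14.5 |
| violet | 10.0 | 28.2 | 16.0 |
| ochre | 0.833 | 2.6 | 0.3 |
| ochre | 1.33 | 5.1 | 0.9 |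
| ochre | 2.00 | 6.5 | 4.6 |
| ochre | 4.00 | 13.3 | 7.7 |
| ochre | 6.00 | 17.9 | 11.3 |
| ochre | 10.0 | 29.7 | 18.2 |

(scatter of a reading: 1 percentage point)

* left-handed product and right-handed product together, in percent of the left-handed substrate and right-handed substrate charged together, at 8.0 min
* excess of left-handed product over right-handed product in the product at 8.0 min
* whether the exchange between left-handed substrate and right-handed substrate keeps pace with the reaction: how far the product's excess at 8.0 min gets from its value without exchange to its value with instant exchange (above 80% keeps pace, below 20% hardly takes part, else lags behind)

- free catalyst is single-handed; left-handed substrate and right-handed substrate are mirror images of each other, charged as a racemate, each of them at the stated concentration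
- at the start none of reagent is dissolved
- candidate steps: reagent + free catalyst + left-handed substrate -> free catalyst + left-handed product; reagent + free catalyst + right-handed substrate -> free catalyst + right-handed product; left-handed substrate + racemization catalyst <-> right-handed substrate + racemization catalyst; racemization catalyst + impurity -> spent catalyst A; reagent + racemization catalyst -> spent catalyst B; gas <-> reagent
- an excess is the difference of the two amounts in percent of their sum
- an excess is below zero if the other one leads

The free catalyst turns each substrate into its product, while the racemization catalyst swaps the substrates. Without the swap both substrates decay under one shared, wandering factor, [reagent][free catalyst], so dividing one logarithmic decay by the other removes time. I called that quotient the decay ratio s, the usual selectivity factor. Without the swap, each substrate's unreacted fraction is 1 − 2·(its product reading). From the last readings: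

violet 2.15, ochre 1.99, mean 2.07

I borrowed violet's right-handed reading at 8.00 min, 14.5%, for the flask. Then s gave the left-handed product:

left-handed product 25.4%, total 39.9%

excess without exchange 27.3%

With instant exchange the substrates stay equal, so the excess is (s − 1)/(s + 1) = 34.9%. Four late readings (violet at 8.00 min and 10.0 min, ochre at 6.00 min and 10.0 min) average:

observed excess 25.0%

That lies below the no-exchange value, but s came from these same readings and assumed no exchange, so this shows only that the assumption holds together. The separate evidence was the comparison of the runs: ochre held more racemization catalyst than violet, yet its late excess, 23.3%, was lower than violet's 26.6%. Exchange that was slow but mattered should have raised ochre's excess, though exchange already instant in both runs fits this too. On that thin ground I committed to exchange hardly taking part.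

The weak link was s, resting on one reading per run. Adding violet at 8.00 min and ochre at 6.00 min, the pooled decay ratio, left logarithmic decay over right, became

s = 1.96

which moved the limits to 25.5% and 32.4%. The observed excess, from those same readings, still sat at the lower one.

The forecast said 38.8%, 25.5% and keeps pace: “Doubling the racemization catalyst also changes nothing, which suggests exchange is already fast compared with reaction.” My reckoning parted from it on the pace.

The flask gave 38.5%, excess 24.5%, and the exchange hardly takes part, at 11% of the way.

    reagent + free catalyst + left-handed substrate → free catalyst + left-handed product (k = 6.90 M⁻² min⁻¹)
    reagent + free catalyst + right-handed substrate → free catalyst + right-handed product (k = 3.70 M⁻² min⁻¹)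
    left-handed substrate + racemization catalyst ⇌ right-handed substrate + racemization catalyst, rate k3*[racemization catalyst]*[left-handed substrate] forward; the back reaction follows from the equilibrium constant (k = 0.630 M⁻¹ min⁻¹)
    racemization catalyst + impurity → spent catalyst A (k = 2000 M⁻¹ min⁻¹)
    reagent + racemization catalyst → spent catalyst B (k = 0.820 M⁻¹ min⁻¹)
    gas ⇌ reagent, rate k6*(csat - [reagent]) (kL = 5.20 min⁻¹)

The forecast's two numbers held and its pace did not, with 23.8% as the flask's excess without exchange. From the flask's right-handed product, 14.5%, s gave an excess of 25.5%. The neighbour with 0.18 M of free catalyst reached 65.9% of product, and its right-handed product was 26.8%. There s gave 38.9% of left-handed product and an excess of 18.4%. That neighbour's excess came out at 18.6%.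

The data stem from a simulated flask on assumed constants; noise was put on by code.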